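**Retrosynthetic overview**

- The target is reached by one global hydrogenolysis of a flavone that carries two benzyl ethers (3',5'-O) and a diphenylmethylene ketal (5,6-O).
- The pyranone ring C is the only skeletal ring made. It is closed last at C4–C4a by intramolecular Friedel–Crafts acylation of an (E)-β-aryloxy-α-methoxyacrylic acid.
- The strategy rests on C4a: it is the only hydrogen-bearing carbon of the pentaoxygenated A ring, ortho to O1 (on C8a) and to the C5 oxygen and para to the C7 methoxyl. It is therefore the only and a strongly activated site for acylation.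
- The acid comes from addition–elimination of the A-ring phenol to a β-chloro-α-methoxycinnamate (C2–O1 bond). That ester comes from a Claisen acylation of methyl methoxyacetate with the B-ring acid chloride (C2–C3 bond).
- The A-ring phenol comes from 2,3-dimethoxyphenol by para-oxidation to the quinone, Thiele–Winter acetoxylation, and ketalisation of the one ortho-diol (the temporary dioxole ring is formed here, before ring C).

Key step: step 10

Remark on the chemistry: the target has no stereocentre and no hindered axis, so it is achiral and no enantioselective step is needed. The only stereochemical element on the route is the alkene geometry of 12–15. These are drawn as the E isomers (carboxyl cis to Cl or OAr); E/Z mixtures are expected, are carried forward, and should converge in steps 8 and 10.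

**Route**

Step 1
Reactants: 1 2,3-dimethoxyphenol
Product: 2 2,3-dimethoxy-1,4-benzoquinone
Conditions: (KSO3)2NO (2.2 equiv), KH2PO4, H2O/acetone, 0 °C to rt
Reagents that add atoms: potassium nitrosodisulfonate (Fremy's salt), [K+].[K+].[O]N(S(=O)(=O)[O-])S(=O)(=O)[O-]
Why: Teuber oxidation, in which the nitroxyl radical oxidises a phenol with a free para position to the p-quinone and delivers the new oxygen to C4 of 1.

Step 2
Reactants: 2 2,3-dimethoxy-1,4-benzoquinone
Product: 3 5,6-dimethoxybenzene-1,2,4-triyl triacetate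
Conditions: Ac2O, H2SO4 (cat.), rt to 40 °C
Reagents that add atoms: acetic anhydride, CC(=O)OC(C)=O
Why: Thiele–Winter acetoxylation (acid-catalysed conjugate addition of acetate, enolisation, acetylation), and because the two free quinone carbons are equivalent by symmetry only one triacetate can form.

Step 3
Reactants: 3 5,6-dimethoxybenzene-1,2,4-triyl triacetate
Product: 5 6,7-dimethoxy-2,2-diphenyl-1,3-benzodioxol-5-ol, via 5,6-dimethoxybenzene-1,2,4-triol 4 (not isolated)
Conditions: HCl (1.25 M in MeOH), reflux, Ar; evaporate; Ph2CCl2 (1.1 equiv), Ph2O, 170 °C, Ar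
Reagents that add atoms: dichlorodiphenylmethane, ClC(Cl)(c1ccccc1)c1ccccc1
Why: Acid-catalysed transesterification frees the triol under non-oxidising conditions, and catechol ketalisation with Ph2CCl2 can bridge only the single ortho-dihydroxy pair as the five-membered benzophenone ketal, which leaves the isolated hydroxyl (the future O1) free.

Step 4
Reactants: 6 3,5-dihydroxy-4-methoxybenzoic acid
Product: 7 benzyl 3,5-bis(benzyloxy)-4-methoxybenzoate
Conditions: BnBr (3.3 equiv), K2CO3, DMF, 60 °C
Reagents that add atoms: benzyl bromide, BrCc1ccccc1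
Why: Williamson etherification of both phenols together with alkylation of the carboxylate, a standard exhaustive benzylation.

Step 5
Reactants: 7 benzyl 3,5-bis(benzyloxy)-4-methoxybenzoate
Product: 8 3,5-bis(benzyloxy)-4-methoxybenzoic acid
Conditions: NaOH, THF/MeOH/H2O, 60 °C; then aq. HCl
Reagents that add atoms: sodium hydroxide, [Na+].[OH-]
Why: Saponification of the benzyl ester by acyl–oxygen cleavage, to which the aryl benzyl and methyl ethers are inert.

Step 6
Reactants: 8 3,5-bis(benzyloxy)-4-methoxybenzoic acid; 9 methyl methoxyacetate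
Product: 11 methyl 3-[3,5-bis(benzyloxy)-4-methoxyphenyl]-2-methoxy-3-oxopropanoate (racemic at C2), via 3,5-bis(benzyloxy)-4-methoxybenzoyl chloride 10 (not isolated)
Conditions: (COCl)2, DMF (cat.), CH2Cl2, rt; evaporate; add to 9 (2.2 equiv)/LiHMDS (2.2 equiv), THF, −78 °C; aq. NH4Cl
Reagents that add atoms: none
Why: Crossed Claisen C-acylation of the lithium ester enolate by a non-enolisable aroyl chloride, with the second equivalent of enolate taken up by the more acidic β-keto ester so that it is not acylated again.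

Step 7
Reactants: 11 methyl 3-[3,5-bis(benzyloxy)-4-methoxyphenyl]-2-methoxy-3-oxopropanoate
Product: 12 methyl (E)-3-[3,5-bis(benzyloxy)-4-methoxyphenyl]-3-chloro-2-methoxyprop-2-enoate (E/Z mixture acceptable)
Conditions: POCl3 (3 equiv), DMF, 0 to 70 °C
Reagents that add atoms: phosphorus oxychloride, O=P(Cl)(Cl)Cl
Why: Vilsmeier–Haack-type chlorination of a β-keto ester, in which the enol oxygen is activated as an iminium ether and replaced by chloride through addition–elimination at the benzylic β-carbon.

Step 8
Reactants: 12 methyl (E)-3-[3,5-bis(benzyloxy)-4-methoxyphenyl]-3-chloro-2-methoxyprop-2-enoate; 5 6,7-dimethoxy-2,2-diphenyl-1,3-benzodioxol-5-ol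
Product: 13 methyl (E)-3-[3,5-bis(benzyloxy)-4-methoxyphenyl]-3-[(6,7-dimethoxy-2,2-diphenyl-1,3-benzodioxol-5-yl)oxy]-2-methoxyprop-2-enoate
Conditions: Cs2CO3, DMF, 80 °C, Ar
Reagents that add atoms: none
Why: Nucleophilic vinylic substitution (addition–elimination), in which the phenoxide adds to the β-carbon to give an ester-stabilised carbanion that expels chloride; with no vinylic hydrogen there is no elimination pathway, and both alkene isomers pass through the same carbanion.

Step 9
Reactants: 13 methyl (E)-3-[3,5-bis(benzyloxy)-4-methoxyphenyl]-3-[(6,7-dimethoxy-2,2-diphenyl-1,3-benzodioxol-5-yl)oxy]-2-methoxyprop-2-enoate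
Product: 14 (E)-3-[3,5-bis(benzyloxy)-4-methoxyphenyl]-3-[(6,7-dimethoxy-2,2-diphenyl-1,3-benzodioxol-5-yl)oxy]-2-methoxyprop-2-enoic acid
Conditions: LiOH, THF/MeOH/H2O, 50 °C; then cold 1 M HCl to pH 3, 0 °C
Reagents that add atoms: lithium hydroxide, [Li+].[OH-]
Why: Saponification of the methyl ester, the step used classically on β-aryloxycinnamic esters, with the base-stable ketal and benzyl ethers untouched and a cold, brief acidification to spare the enol ether.

Step 10
Reactants: 14 (E)-3-[3,5-bis(benzyloxy)-4-methoxyphenyl]-3-[(6,7-dimethoxy-2,2-diphenyl-1,3-benzodioxol-5-yl)oxy]-2-methoxyprop-2-enoic acid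
Product: 16 2-[3,5-bis(benzyloxy)-4-methoxyphenyl]-3,7,8-trimethoxy-5,6-[(diphenylmethylene)dioxy]-4H-chromen-4-one, via mixed trifluoroacetic anhydride 15 (not isolated)
Conditions: (CF3CO)2O (1.5 equiv), CH2Cl2, 0 °C to rt
Reagents that add atoms: none
Why: Trifluoroacetic anhydride turns the acid into the mixed anhydride 15, whose acyl carbon (an incipient acylium ion, stabilised as a vinylogous oxocarbenium by the aryloxy and methoxy groups) is attacked by A-ring C4a, and loss of the proton restores the arene and leaves the C4 carbonyl. The closest known reaction type is the acid-mediated cyclisation of 3-aryloxycinnamic acids to flavones (Ruhemann synthesis), run here as an anhydride-mediated intramolecular Friedel–Crafts acylation. The one ring closed is the six-membered pyranone (O1, C2, C3, C4, C4a, C8a), formed by 6-exo-trig attack of the arene carbon on the anhydride carbonyl. No stereocentre is formed. The step needs acylation at A-ring C4a and not at B-ring C2'/C6' (which would give a five-membered indenone), and it needs the ketal and benzyl ethers to survive: C4a is the only unsubstituted A-ring carbon and is activated ortho by O1 and the C5 oxygen and para by the 7-methoxyl, the carboxyl is cis to the aryloxy group in the E acid, six-membered closure is preferred over five, and the conditions are anhydrous, cold and free of Lewis acid. Any Z isomer should enter the same pathway because the push–pull alkene rotates easily at the acylium (ketene–oxocarbenium) stage.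

Step 11
Reactants: 16 2-[3,5-bis(benzyloxy)-4-methoxyphenyl]-3,7,8-trimethoxy-5,6-[(diphenylmethylene)dioxy]-4H-chromen-4-one
Product: 17 5,6,3',5'-tetrahydroxy-3,7,8,4'-tetramethoxyflavone
Conditions: H2 (1 atm), 10% Pd/C, THF/MeOH, rt; filter under Ar
Reagents that add atoms: none
Why: Catalytic hydrogenolysis cleaves the benzylic C–O bonds of both benzyl ethers and the doubly benzylic C–O bonds of the diphenylmethylene ketal, while the four methyl ethers and the tetrasubstituted C2=C3 bond of the flavone are inert at ambient pressure.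

**Compound list**

1 | 2,3-dimethoxyphenol | COc1cccc(O)c1OC | starting material
2 | 2,3-dimethoxy-1,4-benzoquinone | COC1=C(OC)C(=O)C=CC1=O | intermediate
3 | 5,6-dimethoxybenzene-1,2,4-triyl triacetate | CC(=O)Oc1cc(OC(C)=O)c(OC(C)=O)c(OC)c1OC | intermediate
4 | 5,6-dimethoxybenzene-1,2,4-triol (not isolated) | Oc1cc(O)c(O)c(OC)c1OC | intermediate
5 | 6,7-dimethoxy-2,2-diphenyl-1,3-benzodioxol-5-ol | Oc1cc2OC(c3ccccc3)(c3ccccc3)Oc2c(OC)c1OC | intermediate
6 | 3,5-dihydroxy-4-methoxybenzoic acid | COc1c(O)cc(C(=O)O)cc1O | starting material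
7 | benzyl 3,5-bis(benzyloxy)-4-methoxybenzoate | COc1c(OCc2ccccc2)cc(C(=O)OCc2ccccc2)cc1OCc1ccccc1 | intermediate
8 | 3,5-bis(benzyloxy)-4-methoxybenzoic acid | COc1c(OCc2ccccc2)cc(C(=O)O)cc1OCc1ccccc1 | intermediate
9 | methyl methoxyacetate | COCC(=O)OC | starting material
10 | 3,5-bis(benzyloxy)-4-methoxybenzoyl chloride (not isolated) | COc1c(OCc2ccccc2)cc(C(=O)Cl)cc1OCc1ccccc1 | intermediate
11 | methyl 3-[3,5-bis(benzyloxy)-4-methoxyphenyl]-2-methoxy-3-oxopropanoate (racemic) | COC(=O)C(OC)C(=O)c1cc(OCc2ccccc2)c(OC)c(OCc2ccccc2)c1 | intermediate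
12 | methyl (E)-3-[3,5-bis(benzyloxy)-4-methoxyphenyl]-3-chloro-2-methoxyprop-2-enoate | COC(=O)/C(OC)=C(\Cl)c1cc(OCc2ccccc2)c(OC)c(OCc2ccccc2)c1 | intermediate
13 | methyl (E)-3-[3,5-bis(benzyloxy)-4-methoxyphenyl]-3-[(6,7-dimethoxy-2,2-diphenyl-1,3-benzodioxol-5-yl)oxy]-2-methoxyprop-2-enoate | COC(=O)/C(OC)=C(\Oc1cc2OC(c3ccccc3)(c3ccccc3)Oc2c(OC)c1OC)c1cc(OCc2ccccc2)c(OC)c(OCc2ccccc2)c1 | intermediate
14 | (E)-3-[3,5-bis(benzyloxy)-4-methoxyphenyl]-3-[(6,7-dimethoxy-2,2-diphenyl-1,3-benzodioxol-5-yl)oxy]-2-methoxyprop-2-enoic acid | OC(=O)/C(OC)=C(\Oc1cc2OC(c3ccccc3)(c3ccccc3)Oc2c(OC)c1OC)c1cc(OCc2ccccc2)c(OC)c(OCc2ccccc2)c1 | intermediate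
15 | mixed anhydride of 14 with trifluoroacetic acid (not isolated) | O=C(OC(=O)/C(OC)=C(\Oc1cc2OC(c3ccccc3)(c3ccccc3)Oc2c(OC)c1OC)c1cc(OCc2ccccc2)c(OC)c(OCc2ccccc2)c1)C(F)(F)F | intermediate
16 | 2-[3,5-bis(benzyloxy)-4-methoxyphenyl]-3,7,8-trimethoxy-5,6-[(diphenylmethylene)dioxy]-4H-chromen-4-one | COc1c(OCc2ccccc2)cc(-c2oc3c(OC)c(OC)c4OC(c5ccccc5)(c5ccccc5)Oc4c3c(=O)c2OC)cc1OCc1ccccc1 | intermediate
17 | 5,6,3',5'-tetrahydroxy-3,7,8,4'-tetramethoxyflavone | COc1c(O)cc(-c2oc3c(OC)c(OC)c(O)c(O)c3c(=O)c2OC)cc1O | target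

**Step count**

Total steps: 11. Longest linear sequence: 8 steps (6 to 17 through steps 4–11); the A-ring branch (steps 1–3) joins at step 8.

**Steps most likely to fail**

1. Step 10. The trifluoroacetic acid set free may open the diphenylmethylene ketal before ring closure, or acylation may be diverted to the B ring after alkene isomerisation. The fallback forms the same C4–C4a bond by an anionic Parham-type cyclisation and sets out from 5. NBS in MeCN at 0 °C should brominate the only free ring carbon to give 4-bromo-6,7-dimethoxy-2,2-diphenyl-1,3-benzodioxol-5-ol F1. Addition–elimination of F1 to 12 (Cs2CO3, DMF, 80 °C) should give methyl (E)-3-[3,5-bis(benzyloxy)-4-methoxyphenyl]-3-[(4-bromo-6,7-dimethoxy-2,2-diphenyl-1,3-benzodioxol-5-yl)oxy]-2-methoxyprop-2-enoate F2. Bromine–lithium exchange with n-BuLi in THF at −95 °C should give the aryllithium of the bromo ester F3, which adds to the cis methyl ester and loses methoxide. The fallback comes back to the route at 16 and needs no acid.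

2. Step 8. Addition at the tetrasubstituted β-carbon, deactivated by the α-methoxyl, may be so slow that oxidation of the electron-rich phenoxide or attack at the ester outruns substitution. The fallback replaces addition–elimination by palladium-catalysed C–O cross-coupling and sets out from 11. NaH then PhNTf2 in THF at 0 °C should give methyl (E)-3-[3,5-bis(benzyloxy)-4-methoxyphenyl]-2-methoxy-3-{[(trifluoromethyl)sulfonyl]oxy}prop-2-enoate F4. Coupling of F4 with 5 (Pd2(dba)3, t-BuXPhos, K3PO4, toluene, 90 °C) should come back to the route at 13.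

3. Step 3. The hydroxyhydroquinone may be oxidised by air to the hydroxyquinone during the solvent change, or the third hydroxyl may enter intermolecular ketal formation at 170 °C. The fallback never passes through a triol and sets out from 1.
   - Magnesium-mediated ortho-formylation (MgCl2, Et3N, paraformaldehyde, MeCN, reflux) should give 2-hydroxy-3,4-dimethoxybenzaldehyde F5.
   - NBS in MeCN at 0 °C should brominate para to the hydroxyl to give 5-bromo-2-hydroxy-3,4-dimethoxybenzaldehyde F6.
   - Dakin oxidation (H2O2, aq. NaOH, 0 °C to rt) should pass through 5-bromo-2-hydroxy-3,4-dimethoxyphenyl formate F7, hydrolysed in the flask to 5-bromo-3,4-dimethoxybenzene-1,2-diol F8.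
   - Ph2CCl2 in Ph2O at 170 °C should give 5-bromo-6,7-dimethoxy-2,2-diphenyl-1,3-benzodioxole F9.
   - Palladium-catalysed hydroxylation of the aryl bromide (Pd2(dba)3, t-BuXPhos, KOH, dioxane/H2O, 100 °C) should come back to the route at 5.

**Further compounds**

F1 | step 10 | 4-bromo-6,7-dimethoxy-2,2-diphenyl-1,3-benzodioxol-5-ol | Oc1c(Br)c2OC(c3ccccc3)(c3ccccc3)Oc2c(OC)c1OC
F2 | step 10 | methyl (E)-3-[3,5-bis(benzyloxy)-4-methoxyphenyl]-3-[(4-bromo-6,7-dimethoxy-2,2-diphenyl-1,3-benzodioxol-5-yl)oxy]-2-methoxyprop-2-enoate | COC(=O)/C(OC)=C(\Oc1c(Br)c2OC(c3ccccc3)(c3ccccc3)Oc2c(OC)c1OC)c1cc(OCc2ccccc2)c(OC)c(OCc2ccccc2)c1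
F3 | step 10 | aryllithium of the bromo ester (lithium in place of bromine, not isolated) | COC(=O)/C(OC)=C(\Oc1c([Li])c2OC(c3ccccc3)(c3ccccc3)Oc2c(OC)c1OC)c1cc(OCc2ccccc2)c(OC)c(OCc2ccccc2)c1
F4 | step 8 | methyl (E)-3-[3,5-bis(benzyloxy)-4-methoxyphenyl]-2-methoxy-3-{[(trifluoromethyl)sulfonyl]oxy}prop-2-enoate | COC(=O)/C(OC)=C(\OS(=O)(=O)C(F)(F)F)c1cc(OCc2ccccc2)c(OC)c(OCc2ccccc2)c1
F5 | step 3 | 2-hydroxy-3,4-dimethoxybenzaldehyde | O=Cc1ccc(OC)c(OC)c1O
F6 | step 3 | 5-bromo-2-hydroxy-3,4-dimethoxybenzaldehyde | O=Cc1cc(Br)c(OC)c(OC)c1O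
F7 | step 3 | 5-bromo-2-hydroxy-3,4-dimethoxyphenyl formate (not isolated) | O=COc1cc(Br)c(OC)c(OC)c1O
F8 | step 3 | 5-bromo-3,4-dimethoxybenzene-1,2-diol | Oc1cc(Br)c(OC)c(OC)c1O
F9 | step 3 | 5-bromo-6,7-dimethoxy-2,2-diphenyl-1,3-benzodioxole | Brc1cc2OC(c3ccccc3)(c3ccccc3)Oc2c(OC)c1OC
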